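## The problem

The target is a flavonol: a 4H-chromen-4-one (rings A and C) that carries a 3,4-dioxygenated phenyl ring B on C2. It has no stereocentre, so the task is to build the C6–C3–C6 skeleton and to tell five oxygens apart. O7 is a methyl ether, O3, O5 and O4' are sulfate monoesters, and O3' is a free phenol next to the 4'-sulfate. This pattern runs against innate reactivity: the 5-OH is hydrogen-bonded to C4=O and is the least reactive hydroxyl of a flavonol, yet it must be sulfated, while the unhindered 3'-OH must stay free. O3' therefore needs a blocking group that survives sulfation and then leaves without acid. Aryl sulfate monoesters are ionic, hard to purify and cleaved by acid, so sulfation must come at the very end and every other protecting group must leave before it under conditions that spare the group on O3'. In ring A the oxygens on C5, C7 and C8a are meta to one another and take three different roles (sulfate, methyl ether, ring oxygen O1), and the oxygen on C3 must be set between C2 and C4, where the usual late oxidation of a chalcone is diverted to aurones by a substituent on the future C5. The feature that opens the plan: ring A has oxygen on C5, C7 and C8a alternating with C6, C8 and C4a, and C4a bears the acyl carbon C4. This acylphloroglucinol pattern, with O5 and O1 equivalent before ring C closes and O7 para to C4a, is what a 4-methoxy-2-pyrone with a 2-oxoalkyl chain on C6 gives when its lactone is opened and closed again onto carbon.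

## Retrosynthesis

Target 18 back to 16 (through salt 17): the O3'–CH2Ph bond is cut. Hydrogenolysis is preferred to any acid- or Lewis-acid-labile group on O3' because it is the one deprotection that leaves aryl sulfate salts untouched. The precursor differs only by a benzyl group. The forward reaction must run at neutral pH on a trianion, and the acid form is set free only afterwards.

16 back to 14 (through salt 15): the three O–S bonds are cut. Sulfating last avoids carrying ionic, acid-labile groups through the route. With O3' benzylated and O7 methylated, every remaining hydroxyl of 14 (O3, O5, O4') is to be sulfated, so the reaction need not choose between sites; it only has to go to completion at the chelated 5-OH. 14 is a neutral flavonol that can be purified normally.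

14 back to 13 and then 12: the two MOM acetals are cut, then the C2=C3 double bond is returned to a C2–H/C3–H single bond. MOM is chosen because dilute acid removes it and spares the benzyl ether. The partly saturated ring C of 12 is what an oxa-Michael closure delivers, and its dehydrogenation is driven by formation of the conjugated 4-pyranone. The forward reaction must oxidise C2–C3 without attacking the electron-rich ring A.

12 back to 9 (key disconnection): O1–C2 and the ring-A bond C4a–C5 (equivalent to C4a–C8a) are cut, and C5 is reconnected to O1 through oxygen, so that ring A becomes the 2-pyrone ring of 9. Against the neighbouring cuts (Cα–Cβ aldol of a chalcone, or O1–C2 alone), this one removes the ring-A problem altogether. The methyl ether is already the only ether of the pyrone, the two future hydroxyls are the two lactone oxygens and appear unprotected and equivalent, and O3 is in the chain before ring C exists. 9 has one carbocycle and one heterocycle fewer than 12. The forward reaction must cyclise in the Claisen mode (carbon onto the ester carbonyl) and not in the aldol mode.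

9 back to 8 and 7: the C4–C4a bond is cut, that is, the bond between the exocyclic methyl carbon of pyrone 8 and the acyl carbon. The methyl group of 8 is the vinylogous α-position of the lactone, and its anion is the equivalent of a 2,6-dihydroxy-4-methoxyphenyl anion. The whole C4–C3–C2–ring B unit can therefore arrive as one ester, 7. The forward reaction must be a 1,2-acylation and not a conjugate addition.

7 back to 2 and 4, and these to 1 and 3: the C2=C3 double bond of the cinnamate is cut (aldol addition and elimination), then the two MOM ethers. Aldehyde 1 brings the differentiated catechol (O3' benzylated, O4' free), and glycolate 3 brings O3.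

## Roads not taken

Alternative 1: the most obvious route. Cut O1–C2 and add O3 last; before that, cut the Cα–Cβ bond of a chalcone. Forward: Claisen–Schmidt condensation of purchased 1-(2,6-dihydroxy-4-methoxyphenyl)ethanone A1 with aldehyde 2 to the 2',6'-dihydroxychalcone A2, then Algar–Flynn–Oyamada oxidation with alkaline H2O2 and acid to reach 14. This is shorter by one or two steps on paper. The chosen plan is preferred because the oxidative ring closure has a structural liability exactly here: a second oxygen on C6' (the future O5) steers the phenoxide toward Cα (5-exo closure) and gives the aurone A3. Masking that oxygen costs two operations on ring A without removing the bias, and alkaline peroxide meets an electron-rich chalcone. In the chosen route O3 is placed before ring C exists, ring A never carries a protecting group, and no peroxide is used.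

Alternative 2: cut C4–C4a and O1–C8a in one operation with an aryne. Forward: fluoride converts 3,5-dimethoxy-2-(trimethylsilyl)phenyl trifluoromethanesulfonate A4 into 3,5-dimethoxybenzyne A5. The carboxylate of acid A6 (the acid of ester 7) adds to the aryne carbon remote from the flanking methoxy group, the aryl anion ortho to that methoxy group takes the acyl group (C–O insertion), and oxa-Michael closure gives the 5,7-dimethoxyflavanone A7. The regiochemistry is right, but both ring-A oxygens arrive as methyl ethers. Freeing O5 needs BCl3 or AlCl3, which also cleave the 3'-O-benzyl and MOM ethers, and an unsymmetrical aryne precursor would need silylation between two unlike oxygens. A4 also costs three steps from 3,5-dimethoxyphenol, whereas pyrone 8 is bought and delivers 5-OH free with 7-OMe set.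

Alternative 3: cut C2–C1', a direct union of the chromone and ring B. Forward: C–H arylation at C2 of 5-hydroxy-7-methoxy-3-(methoxymethoxy)-4H-chromen-4-one A8 with boronic acid A9 under Pd(OAc)2 and an oxidant (oxidative Heck type, divalent palladium), giving 13 directly. It is convergent and at the right oxidation level, but A8 has no short access. Its C3 oxygen must come through an ω-oxygenated acetophenone or a chromone epoxide, four to five steps, so the run-up consumes the gain. In the coupling, palladium would have to sit on C3, a fully substituted carbon bearing the OMOM group, and β-hydride elimination toward C2 would need epimerisation through the O-bound enolate. The quinone oxidants also threaten the ring-A phenol. The chosen key step needs no metal and no oxidant.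

Key step: step 5

Assumption: the SMILES shows the three sulfates as free acids; because aryl hydrogen sulfates hydrolyse in acid, the compound is carried as its trisodium salt and the acid form is set free cold in the last operation.

## Route

Step 1
Reactants: 1 3-(benzyloxy)-4-hydroxybenzaldehyde
Product: 2 3-(benzyloxy)-4-(methoxymethoxy)benzaldehyde
Conditions: MOMCl, i-Pr2NEt, CH2Cl2, 0 °C to rt
Reagents that add atoms: chloromethyl methyl ether (MOMCl), COCCl
Why: O-alkylation of the phenol (made acidic by the para formyl group) with an α-chloro ether; the MOM acetal should survive the amide base, Mg(OMe)2 and hot DMSO and later leaves with dilute acid that spares the benzyl ether.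

Step 2
Reactants: 3 methyl glycolate
Product: 4 methyl 2-(methoxymethoxy)acetate
Conditions: MOMCl, i-Pr2NEt, CH2Cl2, 0 °C to rt
Reagents that add atoms: chloromethyl methyl ether (MOMCl), COCCl
Why: MOM protection of a primary alcohol; the glycolate oxygen becomes O3 of the flavonol and carries the same acid-labile group as O4'.

Step 3
Reactants: 2 3-(benzyloxy)-4-(methoxymethoxy)benzaldehyde; 4 methyl 2-(methoxymethoxy)acetate
Product: 7 methyl (2Z)-3-[3-(benzyloxy)-4-(methoxymethoxy)phenyl]-2-(methoxymethoxy)prop-2-enoate, via lithium aldolate 5 (not isolated), via benzylic mesylate 6 (not isolated)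
Conditions: 4, LiN(i-Pr)2, THF, −78 °C; then 2; then MsCl, −78 to 0 °C; then DBU, 0 °C to rt
Reagents that add atoms: none
Why: Ester enolate aldol addition to a non-enolisable aldehyde, O-mesylation of the aldolate and E1cB elimination; the (Z)-isomer (aryl trans to the ester) is the thermodynamic one, and the geometry is without consequence because this double bond becomes C2–C3 of ring C.

Step 4
Reactants: 8 4-methoxy-6-methyl-2H-pyran-2-one; 7 methyl (2Z)-3-[3-(benzyloxy)-4-(methoxymethoxy)phenyl]-2-(methoxymethoxy)prop-2-enoate
Product: 9 6-{(3Z)-4-[3-(benzyloxy)-4-(methoxymethoxy)phenyl]-3-(methoxymethoxy)-2-oxobut-3-en-1-yl}-4-methoxy-2H-pyran-2-one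
Conditions: 8 (2.1 equiv), LiN(i-Pr)2 (2.2 equiv), THF, −78 °C; then 7, −78 to −30 °C; AcOH
Reagents that add atoms: none
Why: Claisen-type C-acylation of the vinylogous lactone enolate formed by deprotonation of the 6-methyl group; the product methylene is more acidic and is deprotonated by the second equivalent of anion, which drives the equilibrium, and 1,2-attack should win because the β-aryl α-alkoxy acrylate is a poor Michael acceptor.

Step 5
Reactants: 9 6-{(3Z)-4-[3-(benzyloxy)-4-(methoxymethoxy)phenyl]-3-(methoxymethoxy)-2-oxobut-3-en-1-yl}-4-methoxy-2H-pyran-2-one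
Product: 12 rac-(2R,3R)-2-[3-(benzyloxy)-4-(methoxymethoxy)phenyl]-5-hydroxy-7-methoxy-3-(methoxymethoxy)-2,3-dihydro-4H-chromen-4-one (trans-flavanone), via ring-opened triketo ester 10 (not isolated), via chalcone 11 (not isolated)
Conditions: Mg(OMe)2 (8 equiv), MeOH, reflux; then 1 M HCl to pH 5, 0 °C
Reagents that add atoms: none
Why: Methoxide on magnesium opens the enol lactone of 9 at the pyrone carbonyl and gives the magnesium-chelated triketo ester 10, whose C2=C3 double bond keeps the ester and the chain cis as they were in the pyrone ring. The methylene between the two ketones (C6 of 10, the future C4a) is the most acidic site; as its magnesium enolate it attacks the ester carbonyl in a Claisen (Dieckmann-type) condensation, a 6-exo-trig closure that forms the C4a–C5 bond, and loss of methoxide followed by enolisation makes ring A aromatic (chalcone 11). The closest known reaction type is the biomimetic Mg(OMe)2-mediated conversion of 6-(2-oxoalkyl)-4-methoxy-2-pyrones into 2-acyl-5-methoxyresorcinols, the polyketide Claisen cyclisation. The selectivity needed is Claisen against the aldol mode (the dienolate carbon next to the ester, C2 of 10, attacking the C7 ketone, which would give a resorcylate); chelation of the 5,7-diketone by magnesium keeps the nucleophile on C6 and is what should secure it. The methoxy group sits on the one pyrone carbon that is not attacked, so it ends up para to the acyl group as 7-OMe, and the two new hydroxyls (from the ring oxygen and the carbonyl oxygen of the lactone) are equivalent, so ring C can close from either without a regiochemical question. Ring C should close in the same medium by 6-endo-trig oxa-Michael addition of a phenoxide to Cβ of the enone. C2 and C3 become stereocentres; the reversible oxa-Michael step and the enolisable C3–H should lead to the racemic trans (diequatorial) isomer under thermodynamic control, and both centres are erased in step 6, so no control is required. Any chalcone 11 that stays open is carried into step 6, which accepts both.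

Step 6
Reactants: 12 rac-(2R,3R)-2-[3-(benzyloxy)-4-(methoxymethoxy)phenyl]-5-hydroxy-7-methoxy-3-(methoxymethoxy)-2,3-dihydro-4H-chromen-4-one
Product: 13 2-[3-(benzyloxy)-4-(methoxymethoxy)phenyl]-5-hydroxy-7-methoxy-3-(methoxymethoxy)-4H-chromen-4-one
Conditions: I2 (0.1 equiv), DMSO, 110 °C
Reagents that add atoms: none
Why: Iodine/DMSO dehydrogenation of a flavanone: iodination of the enol at C3 and loss of HI give the conjugated 4-pyranone, DMSO reoxidises HI to I2 so that iodine and acid stay at a low level, and both stereocentres are removed.

Step 7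
Reactants: 13 2-[3-(benzyloxy)-4-(methoxymethoxy)phenyl]-5-hydroxy-7-methoxy-3-(methoxymethoxy)-4H-chromen-4-one
Product: 14 2-[3-(benzyloxy)-4-hydroxyphenyl]-3,5-dihydroxy-7-methoxy-4H-chromen-4-one (3'-O-benzylrhamnetin)
Conditions: 3 M HCl, MeOH/THF, 50 °C
Reagents that add atoms: none
Why: Acid-catalysed methanolysis of both MOM acetals; the benzyl and methyl ethers and the flavonol core are stable to dilute acid, so exactly the three hydroxyls to be sulfated are freed.

Step 8
Reactants: 14 2-[3-(benzyloxy)-4-hydroxyphenyl]-3,5-dihydroxy-7-methoxy-4H-chromen-4-one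
Product: 16 trisodium 3'-O-benzylrhamnetin 3,5,4'-tri-O-sulfate, via tris(triethylammonium) salt 15 (not isolated)
Conditions: SO3·NEt3 (18 equiv), Et3N, MeCN, 100 °C (microwave); then aq. NaOH to pH 8, evaporation; Sephadex G-10, H2O
Reagents that add atoms: sulfur trioxide–triethylamine complex, CC[N+](CC)(CC)S(=O)(=O)[O-]; sodium hydroxide, [Na+].[OH-]
Why: O-sulfation of phenols and of the C3 enol by an amine–SO3 complex; the large excess and heat are for the chelated 5-OH, and because O3' is benzylated and O7 methylated there is no site that could be sulfated wrongly, so exhaustive sulfation gives the required pattern.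

Step 9
Reactants: 16 trisodium 3'-O-benzylrhamnetin 3,5,4'-tri-O-sulfate
Product: 18 rhamnetin 3,5,4'-tri-O-sulfate (acid form), via trisodium salt 17 (not isolated)
Conditions: H2 (1 atm), Pd/C (10% palladium on carbon), MeOH/H2O, rt; filtration; then 0.1 M HCl (3.0 equiv), 0 °C; Sephadex LH-20 (MeOH), 4 °C; freeze-drying
Reagents that add atoms: none
Why: Hydrogenolysis of the benzyl aryl ether at neutral pH, where sulfate salts are stable and their fully oxidised (hexavalent) sulfur does not poison zerovalent palladium; the three sulfonic acid protons are supplied cold at the very end to limit acid hydrolysis.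

## Compound list

1 | 3-(benzyloxy)-4-hydroxybenzaldehyde | O=Cc1ccc(O)c(OCc2ccccc2)c1 | starting material
2 | 3-(benzyloxy)-4-(methoxymethoxy)benzaldehyde | O=Cc1ccc(OCOC)c(OCc2ccccc2)c1 | intermediate
3 | methyl glycolate | COC(=O)CO | starting material
4 | methyl 2-(methoxymethoxy)acetate | COCOCC(=O)OC | intermediate
5 | lithium aldolate of methyl 3-[3-(benzyloxy)-4-(methoxymethoxy)phenyl]-3-hydroxy-2-(methoxymethoxy)propanoate (racemic, mixture of diastereomers, configuration not defined) | [Li+].COC(=O)C(OCOC)C([O-])c1ccc(OCOC)c(OCc2ccccc2)c1 | intermediate (not isolated)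
6 | methyl 3-[3-(benzyloxy)-4-(methoxymethoxy)phenyl]-2-(methoxymethoxy)-3-[(methylsulfonyl)oxy]propanoate (racemic, mixture of diastereomers, configuration not defined) | COC(=O)C(OCOC)C(OS(C)(=O)=O)c1ccc(OCOC)c(OCc2ccccc2)c1 | intermediate (not isolated)
7 | methyl (2Z)-3-[3-(benzyloxy)-4-(methoxymethoxy)phenyl]-2-(methoxymethoxy)prop-2-enoate | COC(=O)/C(OCOC)=C/c1ccc(OCOC)c(OCc2ccccc2)c1 | intermediate
8 | 4-methoxy-6-methyl-2H-pyran-2-one | COc1cc(C)oc(=O)c1 | starting material
9 | 6-{(3Z)-4-[3-(benzyloxy)-4-(methoxymethoxy)phenyl]-3-(methoxymethoxy)-2-oxobut-3-en-1-yl}-4-methoxy-2H-pyran-2-one | COc1cc(CC(=O)/C(OCOC)=C/c2ccc(OCOC)c(OCc3ccccc3)c2)oc(=O)c1 | intermediate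
10 | methyl (2E,8Z)-9-[3-(benzyloxy)-4-(methoxymethoxy)phenyl]-3-methoxy-8-(methoxymethoxy)-5,7-dioxonona-2,8-dienoate | COC(=O)/C=C(OC)\CC(=O)CC(=O)/C(OCOC)=C/c1ccc(OCOC)c(OCc2ccccc2)c1 | intermediate (not isolated)
11 | (2Z)-3-[3-(benzyloxy)-4-(methoxymethoxy)phenyl]-1-(2,6-dihydroxy-4-methoxyphenyl)-2-(methoxymethoxy)prop-2-en-1-one | COc1cc(O)c(C(=O)/C(OCOC)=C/c2ccc(OCOC)c(OCc3ccccc3)c2)c(O)c1 | intermediate (not isolated)
12 | rac-(2R,3R)-2-[3-(benzyloxy)-4-(methoxymethoxy)phenyl]-5-hydroxy-7-methoxy-3-(methoxymethoxy)-2,3-dihydro-4H-chromen-4-one (trans; one enantiomer drawn) | COCOc1ccc(cc1OCc1ccccc1)[C@@H]2[C@H](C(=O)c3c(O)cc(OC)cc3O2)OCOC | intermediate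
13 | 2-[3-(benzyloxy)-4-(methoxymethoxy)phenyl]-5-hydroxy-7-methoxy-3-(methoxymethoxy)-4H-chromen-4-one | COCOc1ccc(cc1OCc1ccccc1)-c1oc2cc(OC)cc(O)c2c(=O)c1OCOC | intermediate
14 | 2-[3-(benzyloxy)-4-hydroxyphenyl]-3,5-dihydroxy-7-methoxy-4H-chromen-4-one | COc1cc(O)c2c(=O)c(O)c(-c3ccc(O)c(OCc4ccccc4)c3)oc2c1 | intermediate
15 | tris(triethylammonium) 3'-O-benzylrhamnetin 3,5,4'-tri-O-sulfate | COc1cc(OS(=O)(=O)[O-])c2c(=O)c(OS(=O)(=O)[O-])c(-c3ccc(OS(=O)(=O)[O-])c(OCc4ccccc4)c3)oc2c1.CC[NH+](CC)CC.CC[NH+](CC)CC.CC[NH+](CC)CC | intermediate (not isolated)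
16 | trisodium 3'-O-benzylrhamnetin 3,5,4'-tri-O-sulfate | COc1cc(OS(=O)(=O)[O-])c2c(=O)c(OS(=O)(=O)[O-])c(-c3ccc(OS(=O)(=O)[O-])c(OCc4ccccc4)c3)oc2c1.[Na+].[Na+].[Na+] | intermediate
17 | trisodium rhamnetin 3,5,4'-tri-O-sulfate | COc1cc(OS(=O)(=O)[O-])c2c(=O)c(OS(=O)(=O)[O-])c(-c3ccc(OS(=O)(=O)[O-])c(O)c3)oc2c1.[Na+].[Na+].[Na+] | intermediate (not isolated)
18 | rhamnetin 3,5,4'-tri-O-sulfate | COc1cc(OS(=O)(=O)O)c2c(=O)c(OS(=O)(=O)O)c(-c3ccc(OS(=O)(=O)O)c(O)c3)oc2c1 | target

## Step count and least certain steps

Total steps: 9. Longest linear sequence: 8 (steps 1, 3, 4, 5, 6, 7, 8, 9, from aldehyde 1).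

Step 5 (key step). Most likely failure: cyclisation in the aldol mode, or retro-Claisen cleavage of the β-diketone by methoxide, if magnesium chelation of the 5,7-diketone is incomplete; also loss of the enol MOM group during the acidic work-up. The fallback builds ring A from a finished benzene ring. It sets out from aldehyde 2 and returns at 14. Purchased acetophenone A1 is mono-protected (MOMCl, i-Pr2NEt) to 1-[2-hydroxy-4-methoxy-6-(methoxymethoxy)phenyl]ethanone F1. Claisen–Schmidt condensation of F1 with 2 (KOH, EtOH) gives (2E)-3-[3-(benzyloxy)-4-(methoxymethoxy)phenyl]-1-[2-hydroxy-4-methoxy-6-(methoxymethoxy)phenyl]prop-2-en-1-one F2. Algar–Flynn–Oyamada oxidation (H2O2, NaOH, MeOH) gives 2-[3-(benzyloxy)-4-(methoxymethoxy)phenyl]-3-hydroxy-7-methoxy-5-(methoxymethoxy)-4H-chromen-4-one F3, the electron-rich 4-alkoxyaryl ring B being relied on to steer closure to Cβ. 3 M HCl in MeOH then removes both MOM groups and gives 14.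

Step 4. Most likely failure: incomplete acyl transfer, because the conjugated α-alkoxy ester is a weak electrophile and the Claisen equilibrium is pulled only by deprotonation of the product; competing metalation of the pyrone ring carbon C3 would add to the loss. The fallback replaces the equilibrium acylation by addition to a chelating amide. It sets out from ester 7 and returns at 9. Me(MeO)NH·HCl and i-PrMgCl in THF at −20 °C convert 7 into (2Z)-3-[3-(benzyloxy)-4-(methoxymethoxy)phenyl]-N-methoxy-2-(methoxymethoxy)-N-methylprop-2-enamide F4. The lithiated pyrone from 8 adds to F4 to give a chelated tetrahedral adduct that collapses to ketone 9 only on work-up.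

Step 6. Most likely failure: electrophilic iodination of the activated ring A at C6 or C8, and acid-induced loss of the C3 MOM group before the dehydrogenation is complete. The fallback moves the oxidation to the dihydroflavonol stage, where no halogen is needed. It sets out from 12 and returns at 14. 3 M HCl in MeOH removes both MOM groups and gives rac-(2R,3R)-2-[3-(benzyloxy)-4-hydroxyphenyl]-3,5-dihydroxy-7-methoxy-2,3-dihydro-4H-chromen-4-one F5. Autoxidation of its C3 enediolate (air, K2CO3, aqueous DMSO) then gives 14.

Step 8. Most likely failure: incomplete sulfation of the chelated, peri-hindered 5-OH, because each sulfate already installed puts negative charge next to the site still to react; partial hydrolysis during heating and desalting would add to it. The fallback uses neutral, protected sulfate diesters. It sets out from 14 and returns at 16. Cl3CCH2OSO2Cl with NaH in THF gives 3'-O-benzylrhamnetin 3,5,4'-tris(2,2,2-trichloroethyl sulfate) F6, which carries no charge and can be purified on silica. Zinc dust and HCO2NH4 in MeOH remove the trichloroethyl groups by reductive elimination and give triammonium 3'-O-benzylrhamnetin 3,5,4'-tri-O-sulfate F7. Aqueous NaOH to pH 8 and evaporation give 16.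

## Further compounds

F1 | step 5 | 1-[2-hydroxy-4-methoxy-6-(methoxymethoxy)phenyl]ethanone | CC(=O)c1c(O)cc(OC)cc1OCOC
F2 | step 5 | (2E)-3-[3-(benzyloxy)-4-(methoxymethoxy)phenyl]-1-[2-hydroxy-4-methoxy-6-(methoxymethoxy)phenyl]prop-2-en-1-one | COCOc1cc(OC)cc(O)c1C(=O)/C=C/c1ccc(OCOC)c(OCc2ccccc2)c1
F3 | step 5 | 2-[3-(benzyloxy)-4-(methoxymethoxy)phenyl]-3-hydroxy-7-methoxy-5-(methoxymethoxy)-4H-chromen-4-one | COCOc1ccc(cc1OCc1ccccc1)-c1oc2cc(OC)cc(OCOC)c2c(=O)c1O
F4 | step 4 | (2Z)-3-[3-(benzyloxy)-4-(methoxymethoxy)phenyl]-N-methoxy-2-(methoxymethoxy)-N-methylprop-2-enamide | CON(C)C(=O)/C(OCOC)=C/c1ccc(OCOC)c(OCc2ccccc2)c1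
F5 | step 6 | rac-(2R,3R)-2-[3-(benzyloxy)-4-hydroxyphenyl]-3,5-dihydroxy-7-methoxy-2,3-dihydro-4H-chromen-4-one (trans; one enantiomer drawn) | Oc1ccc(cc1OCc1ccccc1)[C@@H]2[C@H](C(=O)c3c(O)cc(OC)cc3O2)O
F6 | step 8 | 3'-O-benzylrhamnetin 3,5,4'-tris(2,2,2-trichloroethyl sulfate) | COc1cc(OS(=O)(=O)OCC(Cl)(Cl)Cl)c2c(=O)c(OS(=O)(=O)OCC(Cl)(Cl)Cl)c(-c3ccc(OS(=O)(=O)OCC(Cl)(Cl)Cl)c(OCc4ccccc4)c3)oc2c1
F7 | step 8 | triammonium 3'-O-benzylrhamnetin 3,5,4'-tri-O-sulfate | COc1cc(OS(=O)(=O)[O-])c2c(=O)c(OS(=O)(=O)[O-])c(-c3ccc(OS(=O)(=O)[O-])c(OCc4ccccc4)c3)oc2c1.[NH4+].[NH4+].[NH4+]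
A1 | alternative 1 | 1-(2,6-dihydroxy-4-methoxyphenyl)ethanone | CC(=O)c1c(O)cc(OC)cc1O
A2 | alternative 1 | (2E)-3-[3-(benzyloxy)-4-(methoxymethoxy)phenyl]-1-(2,6-dihydroxy-4-methoxyphenyl)prop-2-en-1-one | COc1cc(O)c(C(=O)/C=C/c2ccc(OCOC)c(OCc3ccccc3)c2)c(O)c1
A3 | alternative 1 | (2Z)-2-{[3-(benzyloxy)-4-(methoxymethoxy)phenyl]methylidene}-4-hydroxy-6-methoxy-1-benzofuran-3(2H)-one | COc1cc(O)c2C(=O)/C(=C/c3ccc(OCOC)c(OCc4ccccc4)c3)Oc2c1
A4 | alternative 2 | 3,5-dimethoxy-2-(trimethylsilyl)phenyl trifluoromethanesulfonate | COc1cc(OC)c([Si](C)(C)C)c(OS(=O)(=O)C(F)(F)F)c1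
A5 | alternative 2 | 3,5-dimethoxybenzyne (1,2-didehydro-3,5-dimethoxybenzene) | COC1=CC(OC)=CC#C1
A6 | alternative 2 | (2Z)-3-[3-(benzyloxy)-4-(methoxymethoxy)phenyl]-2-(methoxymethoxy)prop-2-enoic acid | OC(=O)/C(OCOC)=C/c1ccc(OCOC)c(OCc2ccccc2)c1
A7 | alternative 2 | rac-(2R,3R)-2-[3-(benzyloxy)-4-(methoxymethoxy)phenyl]-5,7-dimethoxy-3-(methoxymethoxy)-2,3-dihydro-4H-chromen-4-one (trans; one enantiomer drawn) | COCOc1ccc(cc1OCc1ccccc1)[C@@H]2[C@H](C(=O)c3c(OC)cc(OC)cc3O2)OCOC
A8 | alternative 3 | 5-hydroxy-7-methoxy-3-(methoxymethoxy)-4H-chromen-4-one | COCOc1coc2cc(OC)cc(O)c2c1=O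
A9 | alternative 3 | [3-(benzyloxy)-4-(methoxymethoxy)phenyl]boronic acid | COCOc1ccc(B(O)O)cc1OCc1ccccc1
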